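**Retrosynthetic overview**

1. Last disconnection (biomimetic): the benzotropolone is split into (−)-epicatechin, whose catechol ring B becomes the benzo ring, and an epicatechin-gallate isomer with a 2,3,4-trihydroxyphenyl ring B, which supplies C5–C9 of the seven-membered ring and loses C4' as CO2 (peroxidase/H2O2).
2. The galloylated flavan is cut at the ester, then ring C is opened at O1–C8a (not O1–C2). This gives an acyclic (1R,2R) syn alcohol whose ring A is a 2,4,6-trifluorophenyl group; one basic operation closes O1–C8a and installs the C5 and C7 oxygens by SNAr.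
3. Enabling feature: ring A is a phloroglucinol ring. Its oxygen-bearing carbons C8a, C5 and C7 are mutually meta, and C8a and C5 flank C4a symmetrically, so a twofold-symmetric trifluorophenyl ring can stand in for it. Either ortho C–F can become C8a, every new oxygen is meta to the remaining C–F bonds, and the C2–O1 bond is never broken, so syn becomes 2,3-cis.
4. The syn alcohol comes from chelation-controlled addition of a 2,3,4-tris(benzyloxy)phenyl Grignard reagent to an (R)-α-MOM-oxy aldehyde, built from (R)-trityl glycidyl ether and 2,4,6-trifluorophenylmagnesium chloride.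
5. Order of ring formation: ring C of the galloylated unit (step 8), then the seven-membered tropolone ring (step 12); all other rings are bought.

Key step: step 8

Remark: the tropolone is treated as its freely interconverting tautomers (C5=O/C6–OH as drawn), and all four flavan stereocentres are (R), i.e. both units are 2,3-cis.

**Step 1**
Reactants: 1 1-bromo-2,4,6-trifluorobenzene; 2 (R)-trityl glycidyl ether, (2R)-2-[(trityloxy)methyl]oxirane
Product: 4 (2R)-1-(2,4,6-trifluorophenyl)-3-(trityloxy)propan-2-ol, via (2,4,6-trifluorophenyl)magnesium chloride 3 (not isolated)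
Conditions: i-PrMgCl, THF, −15 °C; CuI (10 mol%), then 2, −15 to 0 °C; aq. NH4Cl
Reagents that add atoms: none
Why: Bromine–magnesium exchange of the electron-poor aryl bromide is fast, and the CuI-catalysed opening of the terminal epoxide by the aryl Grignard reagent occurs at the unsubstituted carbon, so the stereocentre of 2 is carried over untouched.

**Step 2**
Reactants: 4 (2R)-1-(2,4,6-trifluorophenyl)-3-(trityloxy)propan-2-ol
Product: 5 1,3,5-trifluoro-2-[(2R)-2-(methoxymethoxy)-3-(trityloxy)propyl]benzene
Conditions: MOMCl, i-Pr2NEt, CH2Cl2, 0 °C to rt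
Reagents that add atoms: chloromethyl methyl ether, COCCl
Why: Standard MOM ether formation under amine base avoids a free alkoxide that could attack an ortho C–F bond, and installs the chelating oxygen needed in step 7.

**Step 3**
Reactants: 5 1,3,5-trifluoro-2-[(2R)-2-(methoxymethoxy)-3-(trityloxy)propyl]benzene
Product: 6 (2R)-2-(methoxymethoxy)-3-(2,4,6-trifluorophenyl)propan-1-ol
Conditions: TsOH·H2O (cat.), MeOH/CH2Cl2, 0 °C to rt
Reagents that add atoms: none
Why: Acid-catalysed detritylation through the trityl cation should be far faster than cleavage of the MOM acetal, and the stereocentre is not involved.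

**Step 4**
Reactants: 6 (2R)-2-(methoxymethoxy)-3-(2,4,6-trifluorophenyl)propan-1-ol
Product: 7 (2R)-2-(methoxymethoxy)-3-(2,4,6-trifluorophenyl)propanal
Conditions: Dess–Martin periodinane, CH2Cl2, 0 °C to rt; used directly
Reagents that add atoms: none
Why: Dess–Martin oxidation gives the α-alkoxy aldehyde under neutral, non-epimerising conditions.

**Step 5**
Reactants: 8 pyrogallol
Product: 9 1,2,3-tris(benzyloxy)benzene
Conditions: BnBr, K2CO3, DMF, 60 °C, under N2
Reagents that add atoms: benzyl bromide, BrCc1ccccc1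
Why: Williamson ether synthesis on all three phenols, run under inert gas because pyrogallol is air-sensitive in base.

**Step 6**
Reactants: 9 1,2,3-tris(benzyloxy)benzene
Product: 10 1-bromo-2,3,4-tris(benzyloxy)benzene
Conditions: NBS, MeCN, 0 °C to rt
Reagents that add atoms: N-bromosuccinimide, O=C1CCC(=O)N1Br
Why: Electrophilic aromatic bromination should go to C4, which is ortho and para to the two outer benzyloxy groups, whereas C5 is activated only by the twisted central one.

**Step 7**
Reactants: 10 1-bromo-2,3,4-tris(benzyloxy)benzene; 7 (2R)-2-(methoxymethoxy)-3-(2,4,6-trifluorophenyl)propanal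
Product: 12 (1R,2R)-2-(methoxymethoxy)-1-[2,3,4-tris(benzyloxy)phenyl]-3-(2,4,6-trifluorophenyl)propan-1-ol, via [2,3,4-tris(benzyloxy)phenyl]magnesium bromide 11 (not isolated)
Conditions: Mg turnings, THF, 40 °C; then added to 7 and MgBr2·OEt2 in CH2Cl2, −78 °C; aq. NH4Cl
Reagents that add atoms: none
Why: Grignard addition under Cram chelate control: magnesium bridges the carbonyl and MOM oxygens and the aryl group adds to the face opposite the benzylic CH2 substituent, which should set the new carbinol centre syn to the C2 oxygen, i.e. (1R,2R).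

**Step 8**
Reactants: 12 (1R,2R)-2-(methoxymethoxy)-1-[2,3,4-tris(benzyloxy)phenyl]-3-(2,4,6-trifluorophenyl)propan-1-ol
Product: 15 (2R,3R)-5,7-bis(benzyloxy)-3-(methoxymethoxy)-2-[2,3,4-tris(benzyloxy)phenyl]chromane, via 5,7-difluorochromane 13 (not isolated), via 7-benzyloxy-5-fluorochromane 14 (not isolated)
Conditions: KOt-Bu (1.1 equiv), DMI (1,3-dimethyl-2-imidazolidinone), 0 °C to rt; then BnOH/KOt-Bu (5 equiv each, premixed), 120 °C, one pot
Reagents that add atoms: benzyl alcohol, OCc1ccccc1
Why: KOt-Bu turns the C1 hydroxyl of 12 into the potassium alkoxide, which adds to an ortho C–F carbon of the trifluorophenyl ring to give a Meisenheimer anion stabilised inductively by the two remaining fluorines; loss of fluoride closes ring C through the O1–C8a bond (13), and potassium benzyl oxide then replaces the fluorides at C7 and C5 in two further addition–elimination steps (via 14). The closest known reaction type is nucleophilic aromatic substitution of aryl fluorides by alkoxides, used intramolecularly to close chroman rings and intermolecularly to make alkoxyarenes from polyfluorobenzenes. Ring C closes in a 6-exo-trig addition–elimination at C8a. No stereocentre is formed: because the C2–O1 bond is never broken, the (1R,2R) syn relationship from step 7 is transferred with retention and becomes the 2,3-cis (2R,3R) configuration, which closures through O1–C2 do not guarantee. The step needs site and chemoselectivity: the two ortho fluorines are equivalent by rotation about the C4–C4a bond so either closure gives the same chromane, the MOM group blocks the five-membered closure through the C3 oxygen, and the base for closure is added before the benzyl oxide so that the intramolecular substitution comes first. Every oxygen introduced is meta to the C–F bonds that remain and so does not deactivate them by resonance, which is why all three substitutions should run in one pot.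

**Step 9**
Reactants: 15 (2R,3R)-5,7-bis(benzyloxy)-3-(methoxymethoxy)-2-[2,3,4-tris(benzyloxy)phenyl]chromane
Product: 16 (2R,3R)-5,7-bis(benzyloxy)-2-[2,3,4-tris(benzyloxy)phenyl]chroman-3-ol
Conditions: conc. aq. HCl (cat.), MeOH/THF, 40 °C
Reagents that add atoms: none
Why: Acid-catalysed acetal exchange with methanol removes the MOM group, while the benzyl aryl ethers are stable and the C2–O1 bond, deactivated towards ionisation by the adjacent C3 oxygen, should not open at this acidity.

**Step 10**
Reactants: 16 (2R,3R)-5,7-bis(benzyloxy)-2-[2,3,4-tris(benzyloxy)phenyl]chroman-3-ol; 17 3,4,5-tris(benzyloxy)benzoic acid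
Product: 18 (2R,3R)-5,7-bis(benzyloxy)-2-[2,3,4-tris(benzyloxy)phenyl]chroman-3-yl 3,4,5-tris(benzyloxy)benzoate
Conditions: DCC, DMAP (cat.), CH2Cl2, rt
Reagents that add atoms: none
Why: Steglich esterification acylates the only free hydroxyl with retention at C3.

**Step 11**
Reactants: 18 (2R,3R)-5,7-bis(benzyloxy)-2-[2,3,4-tris(benzyloxy)phenyl]chroman-3-yl 3,4,5-tris(benzyloxy)benzoate
Product: 19 (2R,3R)-5,7-dihydroxy-2-(2,3,4-trihydroxyphenyl)chroman-3-yl 3,4,5-trihydroxybenzoate
Conditions: H2 (1 atm), Pd(OH)2/C, THF/MeOH, rt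
Reagents that add atoms: none
Why: Catalytic hydrogenolysis should cleave all eight benzyl ethers under neutral conditions without touching the benzoate ester or the cyclic C2–O1 ether.

**Step 12**
Reactants: 19 (2R,3R)-5,7-dihydroxy-2-(2,3,4-trihydroxyphenyl)chroman-3-yl 3,4,5-trihydroxybenzoate; 20 (−)-epicatechin
Product: 23 the target, via epicatechin o-quinone 21 (not isolated), via biaryl adduct 22 (not isolated)
Conditions: horseradish peroxidase (a heme peroxidase), H2O2 (3 equiv, slow addition), acetone/citrate–phosphate buffer pH 5 (1:10), rt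
Reagents that add atoms: none
Why: In this peroxidase-mediated benzotropolone synthesis of the theaflavin type, the enzyme oxidises ring B of 20 to quinone 21, C5' of ring B of 19 (ortho to the 4'-OH, para to the 2'-OH) adds in Michael fashion to C6' of the quinone to give 22, and re-oxidation, closure onto the quinone carbonyl and hydrative oxidative loss of C4' as CO2 should give the tropolone with the galloylated flavan on C7 and all four stereocentres untouched.

**Compound list**

1 | 1-bromo-2,4,6-trifluorobenzene | Fc1cc(F)c(Br)c(F)c1 | starting material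
2 | (R)-trityl glycidyl ether, (2R)-2-[(trityloxy)methyl]oxirane | C1O[C@H]1COC(c1ccccc1)(c1ccccc1)c1ccccc1 | starting material
3 | (2,4,6-trifluorophenyl)magnesium chloride | Fc1cc(F)c([Mg]Cl)c(F)c1 | intermediate
4 | (2R)-1-(2,4,6-trifluorophenyl)-3-(trityloxy)propan-2-ol | O[C@@H](COC(c1ccccc1)(c1ccccc1)c1ccccc1)Cc1c(F)cc(F)cc1F | intermediate
5 | 1,3,5-trifluoro-2-[(2R)-2-(methoxymethoxy)-3-(trityloxy)propyl]benzene | COCO[C@@H](COC(c1ccccc1)(c1ccccc1)c1ccccc1)Cc1c(F)cc(F)cc1F | intermediate
6 | (2R)-2-(methoxymethoxy)-3-(2,4,6-trifluorophenyl)propan-1-ol | COCO[C@@H](CO)Cc1c(F)cc(F)cc1F | intermediate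
7 | (2R)-2-(methoxymethoxy)-3-(2,4,6-trifluorophenyl)propanal | COCO[C@@H](C=O)Cc1c(F)cc(F)cc1F | intermediate
8 | pyrogallol (benzene-1,2,3-triol) | Oc1cccc(O)c1O | starting material
9 | 1,2,3-tris(benzyloxy)benzene | c1ccc(COc2cccc(OCc3ccccc3)c2OCc2ccccc2)cc1 | intermediate
10 | 1-bromo-2,3,4-tris(benzyloxy)benzene | Brc1ccc(OCc2ccccc2)c(OCc2ccccc2)c1OCc1ccccc1 | intermediate
11 | [2,3,4-tris(benzyloxy)phenyl]magnesium bromide | Br[Mg]c1ccc(OCc2ccccc2)c(OCc2ccccc2)c1OCc1ccccc1 | intermediate
12 | (1R,2R)-2-(methoxymethoxy)-1-[2,3,4-tris(benzyloxy)phenyl]-3-(2,4,6-trifluorophenyl)propan-1-ol | COCO[C@@H]([C@H](O)c1ccc(OCc2ccccc2)c(OCc2ccccc2)c1OCc1ccccc1)Cc1c(F)cc(F)cc1F | intermediate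
13 | (2R,3R)-5,7-difluoro-3-(methoxymethoxy)-2-[2,3,4-tris(benzyloxy)phenyl]chromane | COCO[C@@H]1Cc2c(F)cc(F)cc2O[C@@H]1c1ccc(OCc2ccccc2)c(OCc2ccccc2)c1OCc1ccccc1 | intermediate
14 | (2R,3R)-7-(benzyloxy)-5-fluoro-3-(methoxymethoxy)-2-[2,3,4-tris(benzyloxy)phenyl]chromane | COCO[C@@H]1Cc2c(F)cc(OCc3ccccc3)cc2O[C@@H]1c1ccc(OCc2ccccc2)c(OCc2ccccc2)c1OCc1ccccc1 | intermediate
15 | (2R,3R)-5,7-bis(benzyloxy)-3-(methoxymethoxy)-2-[2,3,4-tris(benzyloxy)phenyl]chromane | COCO[C@@H]1Cc2c(OCc3ccccc3)cc(OCc3ccccc3)cc2O[C@@H]1c1ccc(OCc2ccccc2)c(OCc2ccccc2)c1OCc1ccccc1 | intermediate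
16 | (2R,3R)-5,7-bis(benzyloxy)-2-[2,3,4-tris(benzyloxy)phenyl]chroman-3-ol | O[C@@H]1Cc2c(OCc3ccccc3)cc(OCc3ccccc3)cc2O[C@@H]1c1ccc(OCc2ccccc2)c(OCc2ccccc2)c1OCc1ccccc1 | intermediate
17 | 3,4,5-tris(benzyloxy)benzoic acid | OC(=O)c1cc(OCc2ccccc2)c(OCc2ccccc2)c(OCc2ccccc2)c1 | starting material
18 | (2R,3R)-5,7-bis(benzyloxy)-2-[2,3,4-tris(benzyloxy)phenyl]chroman-3-yl 3,4,5-tris(benzyloxy)benzoate | O=C(O[C@@H]1Cc2c(OCc3ccccc3)cc(OCc3ccccc3)cc2O[C@@H]1c1ccc(OCc2ccccc2)c(OCc2ccccc2)c1OCc1ccccc1)c1cc(OCc2ccccc2)c(OCc2ccccc2)c(OCc2ccccc2)c1 | intermediate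
19 | (2R,3R)-5,7-dihydroxy-2-(2,3,4-trihydroxyphenyl)chroman-3-yl 3,4,5-trihydroxybenzoate | O=C(O[C@@H]1Cc2c(O)cc(O)cc2O[C@@H]1c1ccc(O)c(O)c1O)c1cc(O)c(O)c(O)c1 | intermediate
20 | (−)-epicatechin, (2R,3R)-2-(3,4-dihydroxyphenyl)chromane-3,5,7-triol | Oc1ccc(cc1O)[C@H]1Oc2cc(O)cc(O)c2C[C@H]1O | starting material
21 | epicatechin o-quinone, 4-[(2R,3R)-3,5,7-trihydroxychroman-2-yl]cyclohexa-3,5-diene-1,2-dione | O=C1C=CC(=CC1=O)[C@H]1Oc2cc(O)cc(O)c2C[C@H]1O | intermediate
22 | biaryl Michael adduct, (2R,3R)-2-{5-[4,5-dihydroxy-2-[(2R,3R)-3,5,7-trihydroxychroman-2-yl]phenyl]-2,3,4-trihydroxyphenyl}-5,7-dihydroxychroman-3-yl 3,4,5-trihydroxybenzoate | O=C(O[C@@H]1Cc2c(O)cc(O)cc2O[C@@H]1c1cc(-c2cc(O)c(O)cc2[C@H]2Oc3cc(O)cc(O)c3C[C@H]2O)c(O)c(O)c1O)c1cc(O)c(O)c(O)c1 | intermediate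
23 | (2R,3R)-5,7-dihydroxy-2-{3,4,6-trihydroxy-5-oxo-1-[(2R,3R)-3,5,7-trihydroxychroman-2-yl]-5H-benzo[7]annulen-7-yl}chroman-3-yl 3,4,5-trihydroxybenzoate | O=C(O[C@@H]1Cc2c(O)cc(O)cc2O[C@@H]1c1ccc2c([C@H]3Oc4cc(O)cc(O)c4C[C@H]3O)cc(O)c(O)c2c(=O)c1O)c1cc(O)c(O)c(O)c1 | target

**Step count and risks**

Total steps: 12. Longest linear sequence: 10 (steps 1, 2, 3, 4, 7, 8, 9, 10, 11, 12).

Step 8. What may go wrong is incomplete displacement of the last, least activated fluoride, or slow decomposition at the temperature that displacement needs. The fallback moves both intermolecular substitutions to the front, where the ring is still fully activated and forcing conditions are harmless. It sets out from 5: potassium benzyl oxide (2.2 equiv, DMI, 80 °C) should exchange the para and one ortho fluorine and stop there, giving 1,5-bis(benzyloxy)-3-fluoro-2-[(2R)-2-(methoxymethoxy)-3-(trityloxy)propyl]benzene F1. Detritylation as in step 3 gives the primary alcohol (2R)-3-[2,4-bis(benzyloxy)-6-fluorophenyl]-2-(methoxymethoxy)propan-1-ol F2. Dess–Martin oxidation gives the aldehyde (2R)-3-[2,4-bis(benzyloxy)-6-fluorophenyl]-2-(methoxymethoxy)propanal F3. Chelation-controlled addition of 11 as in step 7 gives the syn alcohol (1R,2R)-3-[2,4-bis(benzyloxy)-6-fluorophenyl]-2-(methoxymethoxy)-1-[2,3,4-tris(benzyloxy)phenyl]propan-1-ol F4. KH and 18-crown-6 in THF at 60 °C should then close ring C by a single intramolecular substitution of the one remaining fluoride, and the route is rejoined at 15.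

Step 12. What may go wrong is self-coupling and over-oxidation of both partners when they are oxidised together, or the oxidised ring B of 19 rather than that of 20 starting the coupling. The fallback separates oxidation from coupling and sets out from 20 and 19. Compound 20 alone is oxidised to epicatechin o-quinone 21 with o-chloranil (tetrachloro-1,2-benzoquinone) in acetone/Et2O at −40 °C. Compound 19 is then added under N2 as the only nucleophile for the Michael addition. A second portion of o-chloranil followed by aqueous NaHCO3 in air should complete ring expansion and decarboxylation, returning at 23; no compound outside the list is made.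

Step 7. What may go wrong is poor facial selectivity, with open-chain Felkin–Anh addition competing with the chelate. The fallback replaces substrate-controlled addition by oxidation and reduction, and sets out from the epimer mixture containing 12. Dess–Martin oxidation gives the ketone (2R)-2-(methoxymethoxy)-1-[2,3,4-tris(benzyloxy)phenyl]-3-(2,4,6-trifluorophenyl)propan-1-one F5. Reduction with K[BH(s-Bu)3] in THF at −78 °C, where the potassium counter-ion does not chelate and hydride is delivered in the Felkin–Anh sense anti to the α-MOM-oxy group, should give the syn alcohol and return to the route at 12.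

**Further compounds**

F1 | step 8 | 1,5-bis(benzyloxy)-3-fluoro-2-[(2R)-2-(methoxymethoxy)-3-(trityloxy)propyl]benzene | COCO[C@@H](COC(c1ccccc1)(c1ccccc1)c1ccccc1)Cc1c(F)cc(OCc2ccccc2)cc1OCc1ccccc1
F2 | step 8 | (2R)-3-[2,4-bis(benzyloxy)-6-fluorophenyl]-2-(methoxymethoxy)propan-1-ol | COCO[C@@H](CO)Cc1c(F)cc(OCc2ccccc2)cc1OCc1ccccc1
F3 | step 8 | (2R)-3-[2,4-bis(benzyloxy)-6-fluorophenyl]-2-(methoxymethoxy)propanal | COCO[C@@H](C=O)Cc1c(F)cc(OCc2ccccc2)cc1OCc1ccccc1
F4 | step 8 | (1R,2R)-3-[2,4-bis(benzyloxy)-6-fluorophenyl]-2-(methoxymethoxy)-1-[2,3,4-tris(benzyloxy)phenyl]propan-1-ol | COCO[C@@H]([C@H](O)c1ccc(OCc2ccccc2)c(OCc2ccccc2)c1OCc1ccccc1)Cc1c(F)cc(OCc2ccccc2)cc1OCc1ccccc1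
F0 | step 12 | none | none
F5 | step 7 | (2R)-2-(methoxymethoxy)-1-[2,3,4-tris(benzyloxy)phenyl]-3-(2,4,6-trifluorophenyl)propan-1-one | COCO[C@@H](C(=O)c1ccc(OCc2ccccc2)c(OCc2ccccc2)c1OCc1ccccc1)Cc1c(F)cc(F)cc1F
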